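(The numbers in the tables were computed from invented constants.)

Keep this balance first: each starting material that reacts consumes one partner and becomes target, and target may pass on to isomer of the product, so in these flasks target plus isomer equals partner consumed.

| flask | starting material | partner | temperature | remark | time |
|---|---|---|---|---|---|
| eta | 0.0090 M | 0.60 equiv | 30 °C | run made earlier |  |
| zeta | 0.023 M | 0.60 equiv | 41 °C | run made earlier |  |
| summer | 0.0080 M | 0.600 equiv |  | at 25 °C throughout | 8.0 h |
| midnight | 0.017 M | 0.600 equiv |  | at 25 °C until 2.5 h, from then on at 45 °C | 8.0 h |

| run | time / h | target / % |
|---|---|---|
| eta | 0.417 | 1.7 |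
| eta | 0.667 | 1.3 |
| eta | 1.33 | 2.8 |
| eta | 2.00 | 1.4 |
| eta | 3.00 | 1.5 |
| eta | 6.00 | 4.1 |
| zeta | 0.200 | 2.3 |
| zeta | 0.333 | 2.3 |
| zeta | 0.667 | 6.9 |
| zeta | 0.833 | 10.4 |
| zeta | 1.33 | 13.9 |
| zeta | 2.50 | 14.9 |

(standard deviation of a reading: 1 percentage point)

1. the flask that ends with the higher amount of target, in percent of the starting material charged, or "neither" when 2 percentage points or less lies between them (summer / midnight / neither)
2. final target, as a percentage of the starting material charged, in summer
3. final target, as a percentage of the starting material charged, in midnight

- steps under discussion: starting material + partner + target -> 2 target; starting material + partner -> target; target <-> isomer of the product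
- where the amount of starting material changes, what is given in equivalents or mol% on it follows

Read the late end from the zeta run. Between 0.667 h and 1.33 h its target rises at 0.106 h⁻¹ of the charge, and over the last interval at 0.00855 h⁻¹, a rise of 1 percentage point that the scatter of 1 point covers, so I read the trace as level at 14.9%. Assuming the partner charge of 0.60 equiv was consumed there, the target share, target standing per partner consumed, is 0.248. This is a reading at the zeta temperature. On 0.600 equiv, with the partner consumed and the share taken as unchanged, it gives an estimated level of 14.9%.

Now the clock. At equal equivalents and temperature, I reckon with the step through target, whose rate as a fraction of the charge goes with the square of the concentration. Summer's 8.0 h then count as 6.32 h of the eta run, whose last reading is 4.1%, and summer is colder, so my own figure for summer is below that reading. By that square, midnight needs 4.58 h at the zeta temperature to cover the span of the zeta trace. It has 5.50 h at a warmer temperature, so I expect midnight near that estimated level.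

The forecast says midnight, with 3% in summer and 15% in midnight, reasoning that midnight has “enough to finish, so it reaches the plateau”.

The simulation gives 3.44% in summer and 13.2% in midnight, so midnight ends higher.

    starting material + partner + target → 2 target (k = 4900 L² mol⁻² h⁻¹, Ea = 41.0 kJ mol⁻¹)
    starting material + partner → target (k = 1.20 L mol⁻¹ h⁻¹, Ea = 79.0 kJ mol⁻¹)
    target ⇌ isomer of the product (K = 2.10, k = 0.330 h⁻¹, Ea = 85.0 kJ mol⁻¹, ΔH = 16.0 kJ mol⁻¹)
    (constants at 25 °C)

Midnight ends low because target and isomer interconvert: the run with that conversion, both ways, taken away reaches 59.8%. Partner stands at 12.4% of its charge at 8.00 h, so the target share on the partner consumed gives 13.0%, against 13.2% in the flask.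

Take midnight with 1.50 equiv of partner: starting material becomes the limiting reagent, so the share applies to the whole charge and gives 0.248 of it. The computed flask holds 24.0% target, with 1.1% of the starting material left.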